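The C‑3–C‑4 bond of ring C in the upper epicatechin gallate unit joins an oxygen‑bearing carbon (C‑3) to the carbon benzylic to ring A (C‑4), so it can be made as an aldol bond. An amine‑catalysed oxa‑Michael/aldol condensation joins a ring A salicylaldehyde and a ring B cinnamaldehyde, sets C‑2 and closes ring C in one operation. The formyl group left on C‑3 is later exchanged for oxygen (Baeyer–Villiger), and ketone reduction gives the 2,3‑cis pattern. The precursor is the pair of aldehydes, linked in the flask as an aryloxy enamine. C‑4 oxidation and two orthogonal 4β couplings assemble the trimer before galloylation and hydrogenolysis.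

Key step: step 3

Remark: 3,4,5‑tris(benzyloxy)benzoyl chloride and the prolinol silyl ether catalyst are taken as commercial.

Step 1
Reactants: 1 2,4,6-trihydroxybenzaldehyde
Product: 2 4,6-bis(benzyloxy)-2-hydroxybenzaldehyde
Conditions: BnBr (2.05 equiv), K2CO3, DMF, 0 °C to rt
Reagents that add atoms: benzyl bromide BrCc1ccccc1
Why: Williamson O‑benzylation in which the 4‑hydroxyl reacts first and, once one ortho hydroxyl is benzylated, the last one is held in a hydrogen bond to the formyl group and should stay free.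

Step 2
Reactants: 3 3,4-bis(benzyloxy)benzaldehyde
Product: 4 (E)-3-[3,4-bis(benzyloxy)phenyl]prop-2-enal
Conditions: Ph3P=CHCHO, toluene, 80 °C
Reagents that add atoms: (triphenylphosphoranylidene)acetaldehyde O=CC=P(c1ccccc1)(c1ccccc1)c1ccccc1
Why: Wittig olefination with a formyl‑stabilized ylide, which should give the E enal.

Step 3
Reactants: 2 4,6-bis(benzyloxy)-2-hydroxybenzaldehyde; 4 (E)-3-[3,4-bis(benzyloxy)phenyl]prop-2-enal
Product: 6 (2R)-5,7-bis(benzyloxy)-2-[3,4-bis(benzyloxy)phenyl]-2H-chromene-3-carbaldehyde, via oxa-Michael enamine 5 (not isolated)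
Conditions: (S)-2-[diphenyl(trimethylsilyloxy)methyl]pyrrolidine (20 mol %), 2-nitrobenzoic acid (20 mol %), 4 Å MS, toluene, rt
Reagents that add atoms: none
Why: Iminium activation of enal 4 lets the free phenol of 2 add to the β‑carbon (oxa‑Michael, forming O‑1–C‑2) to give enamine 5, whose nucleophilic carbon (C‑3) then attacks the ring A formyl carbon (C‑4) in an intramolecular aldol addition; loss of water and iminium hydrolysis release 6 and the catalyst. The closest known reaction type is the amine‑catalysed domino oxa‑Michael/aldol condensation of salicylaldehydes with cinnamaldehydes. Ring C is closed by the C‑3–C‑4 bond in a 6‑(enolexo)‑exo‑trig aldol closure. The only new stereocenter, C‑2, is set in the oxa‑Michael step by the catalyst: its diphenyl(silyloxy)methyl group shields one face of the E iminium ion, so the phenol should add to the open face and give 2R (the mirror‑image catalyst would give 2S). The step needs cross‑selectivity and retention of the C‑2 configuration: 2 has a single free hydroxyl and a non‑enolizable aldehyde that can only be the aldol acceptor, and the irreversible dehydration to the conjugated chromene takes the adduct out of the reversible oxa‑Michael equilibrium. The formyl group left on C‑3 is a placeholder for the C‑3 oxygen.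

Step 4
Reactants: 6 (2R)-5,7-bis(benzyloxy)-2-[3,4-bis(benzyloxy)phenyl]-2H-chromene-3-carbaldehyde
Product: 8 (2R)-5,7-bis(benzyloxy)-2-[3,4-bis(benzyloxy)phenyl]chroman-3-one, via enol formate 7 (not isolated)
Conditions: mCPBA (1.05 equiv), Na2HPO4, CH2Cl2, 0 °C; then KHCO3, MeOH/THF, 0 °C
Reagents that add atoms: 3-chloroperoxybenzoic acid O=C(OO)c1cccc(Cl)c1
Why: Baeyer–Villiger oxidation of the α‑branched enal, in which the electron‑rich vinyl carbon C‑3 migrates to oxygen to give enol formate 7, whose mild methanolysis frees the enol that tautomerizes to the ketone without involving C‑2.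

Step 5
Reactants: 8 (2R)-5,7-bis(benzyloxy)-2-[3,4-bis(benzyloxy)phenyl]chroman-3-one
Product: 9 (2R,3R)-5,7-bis(benzyloxy)-2-[3,4-bis(benzyloxy)phenyl]chroman-3-ol (5,7,3',4'-tetra-O-benzyl-(−)-epicatechin)
Conditions: LiBH(s-Bu)3 (L-Selectride), LiBr, THF, −78 °C
Reagents that add atoms: none
Why: The bulky hydride attacks the C‑3 carbonyl equatorially, away from the C‑2 aryl group, which should give the axial 3‑hydroxyl cis to the aryl group as in the known reduction of flavan‑3‑ones to 2,3‑cis flavan‑3‑ols.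

Step 6
Reactants: 9 5,7,3',4'-tetra-O-benzyl-(−)-epicatechin
Product: 10 4β-(2-ethoxyethoxy)-5,7,3',4'-tetra-O-benzylepicatechin (4-alkoxy trans to 3-OH)
Conditions: DDQ (2 equiv), 2-ethoxyethanol, CH2Cl2, rt
Reagents that add atoms: 2-ethoxyethanol CCOCCO
Why: DDQ abstracts hydride from the benzylic C‑4 activated by ring A and the cation (quinone methide) is trapped by the alcohol from the face trans to the C‑3 hydroxyl, the established entry to 4β‑alkoxy flavan‑3‑ols.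

Step 7
Reactants: 10 4β-(2-ethoxyethoxy)-5,7,3',4'-tetra-O-benzylepicatechin
Product: 11 6,8-dibromo-4β-(2-ethoxyethoxy)-5,7,3',4'-tetra-O-benzylepicatechin
Conditions: NBS (2.1 equiv), CH2Cl2, −20 °C to rt
Reagents that add atoms: N-bromosuccinimide O=C1CCC(=O)N1Br
Why: Electrophilic bromination of the phloroglucinol‑type ring A at both free positions (C‑8, then C‑6), which removes this unit as a nucleophile in the couplings that follow.

Step 8
Reactants: 10 4β-(2-ethoxyethoxy)-5,7,3',4'-tetra-O-benzylepicatechin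
Product: 12 8-bromo-4β-(2-ethoxyethoxy)-5,7,3',4'-tetra-O-benzylepicatechin
Conditions: NBS (1.0 equiv), CH2Cl2, −78 to −20 °C
Reagents that add atoms: N-bromosuccinimide O=C1CCC(=O)N1Br
Why: With one equivalent of NBS at low temperature, bromination should stop at the more nucleophilic C‑8, leaving C‑6 as the only nucleophilic ring A position.

Step 9
Reactants: 12 8-bromo-4β-(2-ethoxyethoxy)-5,7,3',4'-tetra-O-benzylepicatechin
Product: 13 8-bromo-4β-(2,6-dimethylphenylthio)-5,7,3',4'-tetra-O-benzylepicatechin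
Conditions: 2,6-dimethylbenzenethiol (3 equiv), BF3·OEt2 (0.5 equiv), CH2Cl2, −78 to −30 °C
Reagents that add atoms: 2,6-dimethylbenzenethiol Cc1cccc(C)c1S
Why: Lewis acid ionization of the C‑4 ether and capture of the cation by the thiol trans to the C‑3 hydroxyl (as in thiolysis of proanthocyanidins) gives the 4β thioether, a latent leaving group that a hard Lewis acid does not activate.

Step 10
Reactants: 11 6,8-dibromo-4β-(2-ethoxyethoxy)-5,7,3',4'-tetra-O-benzylepicatechin; 13 8-bromo-4β-(2,6-dimethylphenylthio)-5,7,3',4'-tetra-O-benzylepicatechin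
Product: 14 6,8-dibromo-5,7,3',4'-tetra-O-benzylepicatechin-(4β→6)-8-bromo-4β-(2,6-dimethylphenylthio)-5,7,3',4'-tetra-O-benzylepicatechin
Conditions: 13 (1.5 equiv), BF3·OEt2, 4 Å MS, CH2Cl2, −78 to −30 °C
Reagents that add atoms: none
Why: Friedel–Crafts‑type interflavan coupling in which BF3·OEt2 ionizes only the C‑4 ether of 11 and the cation is attacked trans to its C‑3 hydroxyl by C‑6 of 13, the single free ring A position in the mixture, which fixes the 4β→6 bond.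

Step 11
Reactants: 15 (+)-catechin
Product: 16 3,5,7,3',4'-penta-O-benzyl-(+)-catechin
Conditions: NaH (6 equiv), BnBr (6 equiv), DMF, −10 °C to rt
Reagents that add atoms: benzyl bromide BrCc1ccccc1
Why: Exhaustive Williamson benzylation of the four phenols and the secondary alcohol, so that the bottom C‑3 oxygen stays out of the later galloylation.

Step 12
Reactants: 14 dimer thioether; 16 3,5,7,3',4'-penta-O-benzyl-(+)-catechin
Product: 17 protected trimer diol
Conditions: 16 (3 equiv), AgBF4, 4 Å MS, THF, 0 °C, dark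
Reagents that add atoms: none
Why: The thiophilic AgBF4 ionizes the C‑4 thioether of the middle unit and the cation is captured trans to the C‑3 hydroxyl by C‑8, the most nucleophilic position of 16, as in AgBF4‑promoted chain extension of 4‑thio flavans.

Step 13
Reactants: 17 trimer diol; 18 3,4,5-tris(benzyloxy)benzoyl chloride
Product: 19 bis-3-O-[3,4,5-tris(benzyloxy)benzoyl] ester of 17 (esters on C-3 of the top and middle units)
Conditions: 18 (4 equiv), Et3N, DMAP, CH2Cl2, rt to 40 °C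
Reagents that add atoms: none
Why: DMAP‑catalysed acylation of the two remaining secondary hydroxyls, while the benzylated bottom C‑3 oxygen cannot react.

Step 14
Reactants: 19 protected trimer digallate
Product: 20 CNP0112921.1
Conditions: H2 (1 atm), Pd(OH)2/C, NaOAc (sodium acetate), THF/MeOH/H2O, rt
Reagents that add atoms: none
Why: Hydrogenolysis should remove all nineteen benzyl ethers and the three aryl bromides in one operation, the acetate buffer taking up HBr so that the acid‑labile interflavan bonds and the gallate esters survive.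

Compound list
1 | 2,4,6-trihydroxybenzaldehyde | O=Cc1c(O)cc(O)cc1O | starting material
2 | 4,6-bis(benzyloxy)-2-hydroxybenzaldehyde | O=Cc1c(O)cc(OCc2ccccc2)cc1OCc1ccccc1 | intermediate
3 | 3,4-bis(benzyloxy)benzaldehyde | O=Cc1ccc(OCc2ccccc2)c(OCc2ccccc2)c1 | starting material
4 | (E)-3-[3,4-bis(benzyloxy)phenyl]prop-2-enal | O=C/C=C/c1ccc(OCc2ccccc2)c(OCc2ccccc2)c1 | intermediate
5 | oxa-Michael enamine: (S)-2-[diphenyl(trimethylsilyloxy)methyl]-1-[(1E,3S)-3-[3,4-bis(benzyloxy)phenyl]-3-[3,5-bis(benzyloxy)-2-formylphenoxy]prop-1-enyl]pyrrolidine | O=Cc1c(O[C@@H](/C=C/N2CCC[C@H]2C(c2ccccc2)(c2ccccc2)O[Si](C)(C)C)c2ccc(OCc3ccccc3)c(OCc3ccccc3)c2)cc(OCc2ccccc2)cc1OCc1ccccc1 | intermediate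
6 | (2R)-5,7-bis(benzyloxy)-2-[3,4-bis(benzyloxy)phenyl]-2H-chromene-3-carbaldehyde | O=CC1=Cc2c(OCc3ccccc3)cc(OCc3ccccc3)cc2O[C@@H]1c1ccc(OCc2ccccc2)c(OCc2ccccc2)c1 | intermediate
7 | (2R)-5,7-bis(benzyloxy)-2-[3,4-bis(benzyloxy)phenyl]-2H-chromen-3-yl formate | O=COC1=Cc2c(OCc3ccccc3)cc(OCc3ccccc3)cc2O[C@@H]1c1ccc(OCc2ccccc2)c(OCc2ccccc2)c1 | intermediate
8 | (2R)-5,7-bis(benzyloxy)-2-[3,4-bis(benzyloxy)phenyl]chroman-3-one | O=C1Cc2c(OCc3ccccc3)cc(OCc3ccccc3)cc2O[C@@H]1c1ccc(OCc2ccccc2)c(OCc2ccccc2)c1 | intermediate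
9 | (2R,3R)-5,7-bis(benzyloxy)-2-[3,4-bis(benzyloxy)phenyl]chroman-3-ol (5,7,3',4'-tetra-O-benzyl-(−)-epicatechin) | O[C@@H]1Cc2c(OCc3ccccc3)cc(OCc3ccccc3)cc2O[C@@H]1c1ccc(OCc2ccccc2)c(OCc2ccccc2)c1 | intermediate
10 | 4β-(2-ethoxyethoxy)-5,7,3',4'-tetra-O-benzylepicatechin (2-aryl and 3-OH cis, 4-alkoxy trans to 3-OH) | O[C@@H]1[C@@H](OCCOCC)c2c(OCc3ccccc3)cc(OCc3ccccc3)cc2O[C@@H]1c1ccc(OCc2ccccc2)c(OCc2ccccc2)c1 | intermediate
11 | 6,8-dibromo-4β-(2-ethoxyethoxy)-5,7,3',4'-tetra-O-benzylepicatechin | O[C@@H]1[C@@H](OCCOCC)c2c(OCc3ccccc3)c(Br)c(OCc3ccccc3)c(Br)c2O[C@@H]1c1ccc(OCc2ccccc2)c(OCc2ccccc2)c1 | intermediate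
12 | 8-bromo-4β-(2-ethoxyethoxy)-5,7,3',4'-tetra-O-benzylepicatechin | O[C@@H]1[C@@H](OCCOCC)c2c(OCc3ccccc3)cc(OCc3ccccc3)c(Br)c2O[C@@H]1c1ccc(OCc2ccccc2)c(OCc2ccccc2)c1 | intermediate
13 | 8-bromo-4β-(2,6-dimethylphenylthio)-5,7,3',4'-tetra-O-benzylepicatechin | O[C@@H]1[C@@H](Sc2c(C)cccc2C)c2c(OCc3ccccc3)cc(OCc3ccccc3)c(Br)c2O[C@@H]1c1ccc(OCc2ccccc2)c(OCc2ccccc2)c1 | intermediate
14 | 6,8-dibromo-5,7,3',4'-tetra-O-benzylepicatechin-(4β→6)-8-bromo-4β-(2,6-dimethylphenylthio)-5,7,3',4'-tetra-O-benzylepicatechin | O[C@@H]1[C@@H](c2c(OCc4ccccc4)c(Br)c3c(c2OCc2ccccc2)[C@H](Sc2c(C)cccc2C)[C@@H](O)[C@@H](c2ccc(OCc4ccccc4)c(OCc4ccccc4)c2)O3)c2c(OCc3ccccc3)c(Br)c(OCc3ccccc3)c(Br)c2O[C@@H]1c1ccc(OCc2ccccc2)c(OCc2ccccc2)c1 | intermediate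
15 | (+)-catechin, (2R,3S) | O[C@H]1Cc2c(O)cc(O)cc2O[C@@H]1c1ccc(O)c(O)c1 | starting material
16 | 3,5,7,3',4'-penta-O-benzyl-(+)-catechin | c1ccccc1CO[C@H]1Cc2c(OCc3ccccc3)cc(OCc3ccccc3)cc2O[C@@H]1c1ccc(OCc2ccccc2)c(OCc2ccccc2)c1 | intermediate
17 | protected trimer diol | O[C@@H]1[C@@H](c2c(OCc4ccccc4)c(Br)c3c(c2OCc2ccccc2)[C@H](c2c(OCc4ccccc4)cc(OCc4ccccc4)c4c2O[C@H](c2ccc(OCc5ccccc5)c(OCc5ccccc5)c2)[C@@H](OCc2ccccc2)C4)[C@@H](O)[C@@H](c2ccc(OCc4ccccc4)c(OCc4ccccc4)c2)O3)c2c(OCc3ccccc3)c(Br)c(OCc3ccccc3)c(Br)c2O[C@@H]1c1ccc(OCc2ccccc2)c(OCc2ccccc2)c1 | intermediate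
18 | 3,4,5-tris(benzyloxy)benzoyl chloride | O=C(Cl)c1cc(OCc2ccccc2)c(OCc2ccccc2)c(OCc2ccccc2)c1 | starting material
19 | bis-3-O-[3,4,5-tris(benzyloxy)benzoyl] ester of 17 (top and middle units) | O=C(O[C@@H]1[C@@H](c2c(OCc4ccccc4)c(Br)c3c(c2OCc2ccccc2)[C@H](c2c(OCc4ccccc4)cc(OCc4ccccc4)c4c2O[C@H](c2ccc(OCc5ccccc5)c(OCc5ccccc5)c2)[C@@H](OCc2ccccc2)C4)[C@@H](OC(=O)c2cc(OCc4ccccc4)c(OCc4ccccc4)c(OCc4ccccc4)c2)[C@@H](c2ccc(OCc4ccccc4)c(OCc4ccccc4)c2)O3)c2c(OCc3ccccc3)c(Br)c(OCc3ccccc3)c(Br)c2O[C@@H]1c1ccc(OCc2ccccc2)c(OCc2ccccc2)c1)c1cc(OCc2ccccc2)c(OCc2ccccc2)c(OCc2ccccc2)c1 | intermediate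
20 | CNP0112921.1 | O=C(O[C@@H]1[C@@H](c2c(O)cc3c(c2O)[C@H](c2c(O)cc(O)c4c2O[C@H](c2ccc(O)c(O)c2)[C@@H](O)C4)[C@@H](OC(=O)c2cc(O)c(O)c(O)c2)[C@@H](c2ccc(O)c(O)c2)O3)c2c(O)cc(O)cc2O[C@@H]1c1ccc(O)c(O)c1)c1cc(O)c(O)c(O)c1 | target

Total step count: 14. Longest linear sequence: 11 steps (1, 3, 4, 5, 6, 8, 9, 10, 12, 13, 14).

Steps most likely to fail

Step 3. The oxa‑Michael addition and iminium formation may be slow with these electron‑rich, doubly ortho‑substituted partners, and the C‑2 configuration may erode by reversible ring opening of the chromene under amine catalysis. In the fallback, stereocontrol moves from the ring closure to a later dynamic kinetic resolution. It sets out from 2 and 4, which are condensed with an achiral amine (pyrrolidine, benzoic acid, toluene, 60 °C) to the racemic 5,7-bis(benzyloxy)-2-[3,4-bis(benzyloxy)phenyl]-2H-chromene-3-carbaldehyde F1. Peracid oxidation as in step 4 should give the racemic 5,7-bis(benzyloxy)-2-[3,4-bis(benzyloxy)phenyl]-2H-chromen-3-yl formate F2, and its methanolysis the racemic 5,7-bis(benzyloxy)-2-[3,4-bis(benzyloxy)phenyl]chroman-3-one F3. Asymmetric transfer hydrogenation of this readily enolized ketone (RuCl(p-cymene)[TsDPEN] in the enantiomeric form that gives the 3R carbinol, HCO2H/Et3N) should reduce it with dynamic kinetic resolution to the cis alcohol. The route is rejoined at 9.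

Step 10. The arylthio group of 13 may transfer to the cation derived from 11, and attack by the hindered C‑6 between two benzyloxy groups may be sluggish, so that the cation decomposes instead. The fallback reverses the order of the two interflavan bonds and needs no sulfide. It sets out from 12 and 16, which are coupled first (TMSOTf, CH2Cl2, −78 °C) to 8-bromo-5,7,3',4'-tetra-O-benzylepicatechin-(4β→8)-3,5,7,3',4'-penta-O-benzylcatechin F4. NBS (1 equiv, −40 °C) should brominate the more electron‑rich free position, C‑6 of the catechin unit, to give 8-bromo-5,7,3',4'-tetra-O-benzylepicatechin-(4β→8)-6-bromo-3,5,7,3',4'-penta-O-benzylcatechin F5. Its only free ring A position, C‑6 of the epicatechin unit, is then coupled with 11 (TMSOTf, −78 to −30 °C) to the protected trimer F6. Acylation with 18 as in step 13 gives its bis-3-O-[3,4,5-tris(benzyloxy)benzoyl] ester F7, and hydrogenolysis as in step 14 returns to the route at 20.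

Step 4. The peracid may over‑oxidize the electron‑rich enol formate or ring A, and the C‑2 configuration may be lost by enolization of the ketone during formate cleavage. The fallback exchanges the formyl carbon for nitrogen instead of oxygen. It sets out from 6, which is oxidized (NaClO2, NaH2PO4, 2-methyl-2-butene, t-BuOH/H2O) to (2R)-5,7-bis(benzyloxy)-2-[3,4-bis(benzyloxy)phenyl]-2H-chromene-3-carboxylic acid F8. Diphenylphosphoryl azide and Et3N in toluene/t-BuOH at 80 °C convert it through (2R)-5,7-bis(benzyloxy)-2-[3,4-bis(benzyloxy)phenyl]-2H-chromene-3-carbonyl azide F9 and (2R)-5,7-bis(benzyloxy)-2-[3,4-bis(benzyloxy)phenyl]-3-isocyanato-2H-chromene F10 (Curtius rearrangement) into tert-butyl N-[(2R)-5,7-bis(benzyloxy)-2-[3,4-bis(benzyloxy)phenyl]-2H-chromen-3-yl]carbamate F11. Hydrolysis of this enecarbamate with aqueous HCl in THF at 0 °C to rt should give the ketone and tert-butyl carbamate, rejoining the route at 8.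

Further compounds
F1 | step 3 | racemic 5,7-bis(benzyloxy)-2-[3,4-bis(benzyloxy)phenyl]-2H-chromene-3-carbaldehyde | O=CC1=Cc2c(OCc3ccccc3)cc(OCc3ccccc3)cc2OC1c1ccc(OCc2ccccc2)c(OCc2ccccc2)c1
F2 | step 3 | racemic 5,7-bis(benzyloxy)-2-[3,4-bis(benzyloxy)phenyl]-2H-chromen-3-yl formate | O=COC1=Cc2c(OCc3ccccc3)cc(OCc3ccccc3)cc2OC1c1ccc(OCc2ccccc2)c(OCc2ccccc2)c1
F3 | step 3 | racemic 5,7-bis(benzyloxy)-2-[3,4-bis(benzyloxy)phenyl]chroman-3-one | O=C1Cc2c(OCc3ccccc3)cc(OCc3ccccc3)cc2OC1c1ccc(OCc2ccccc2)c(OCc2ccccc2)c1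
F4 | step 10 | 8-bromo-5,7,3',4'-tetra-O-benzylepicatechin-(4β→8)-3,5,7,3',4'-penta-O-benzylcatechin | O[C@@H]1[C@@H](c2c(OCc3ccccc3)cc(OCc3ccccc3)c3c2O[C@H](c2ccc(OCc4ccccc4)c(OCc4ccccc4)c2)[C@@H](OCc2ccccc2)C3)c2c(OCc3ccccc3)cc(OCc3ccccc3)c(Br)c2O[C@@H]1c1ccc(OCc2ccccc2)c(OCc2ccccc2)c1
F5 | step 10 | 8-bromo-5,7,3',4'-tetra-O-benzylepicatechin-(4β→8)-6-bromo-3,5,7,3',4'-penta-O-benzylcatechin | O[C@@H]1[C@@H](c2c(OCc3ccccc3)c(Br)c(OCc3ccccc3)c3c2O[C@H](c2ccc(OCc4ccccc4)c(OCc4ccccc4)c2)[C@@H](OCc2ccccc2)C3)c2c(OCc3ccccc3)cc(OCc3ccccc3)c(Br)c2O[C@@H]1c1ccc(OCc2ccccc2)c(OCc2ccccc2)c1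
F6 | step 10 | protected trimer | O[C@@H]1[C@@H](c2c(OCc4ccccc4)c(Br)c3c(c2OCc2ccccc2)[C@H](c2c(OCc4ccccc4)c(Br)c(OCc4ccccc4)c4c2O[C@H](c2ccc(OCc5ccccc5)c(OCc5ccccc5)c2)[C@@H](OCc2ccccc2)C4)[C@@H](O)[C@@H](c2ccc(OCc4ccccc4)c(OCc4ccccc4)c2)O3)c2c(OCc3ccccc3)c(Br)c(OCc3ccccc3)c(Br)c2O[C@@H]1c1ccc(OCc2ccccc2)c(OCc2ccccc2)c1
F7 | step 10 | bis-3-O-[3,4,5-tris(benzyloxy)benzoyl] ester of F6 (top and middle units) | O=C(O[C@@H]1[C@@H](c2c(OCc4ccccc4)c(Br)c3c(c2OCc2ccccc2)[C@H](c2c(OCc4ccccc4)c(Br)c(OCc4ccccc4)c4c2O[C@H](c2ccc(OCc5ccccc5)c(OCc5ccccc5)c2)[C@@H](OCc2ccccc2)C4)[C@@H](OC(=O)c2cc(OCc4ccccc4)c(OCc4ccccc4)c(OCc4ccccc4)c2)[C@@H](c2ccc(OCc4ccccc4)c(OCc4ccccc4)c2)O3)c2c(OCc3ccccc3)c(Br)c(OCc3ccccc3)c(Br)c2O[C@@H]1c1ccc(OCc2ccccc2)c(OCc2ccccc2)c1)c1cc(OCc2ccccc2)c(OCc2ccccc2)c(OCc2ccccc2)c1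
F8 | step 4 | (2R)-5,7-bis(benzyloxy)-2-[3,4-bis(benzyloxy)phenyl]-2H-chromene-3-carboxylic acid | O=C(O)C1=Cc2c(OCc3ccccc3)cc(OCc3ccccc3)cc2O[C@@H]1c1ccc(OCc2ccccc2)c(OCc2ccccc2)c1
F9 | step 4 | (2R)-5,7-bis(benzyloxy)-2-[3,4-bis(benzyloxy)phenyl]-2H-chromene-3-carbonyl azide | [N-]=[N+]=NC(=O)C1=Cc2c(OCc3ccccc3)cc(OCc3ccccc3)cc2O[C@@H]1c1ccc(OCc2ccccc2)c(OCc2ccccc2)c1
F10 | step 4 | (2R)-5,7-bis(benzyloxy)-2-[3,4-bis(benzyloxy)phenyl]-3-isocyanato-2H-chromene | O=C=NC1=Cc2c(OCc3ccccc3)cc(OCc3ccccc3)cc2O[C@@H]1c1ccc(OCc2ccccc2)c(OCc2ccccc2)c1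
F11 | step 4 | tert-butyl N-[(2R)-5,7-bis(benzyloxy)-2-[3,4-bis(benzyloxy)phenyl]-2H-chromen-3-yl]carbamate | CC(C)(C)OC(=O)NC1=Cc2c(OCc3ccccc3)cc(OCc3ccccc3)cc2O[C@@H]1c1ccc(OCc2ccccc2)c(OCc2ccccc2)c1
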